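Everything rests on cutting the cycloheptane ring into a three-carbon unit, C10(H)(CH3)–C9–C8, and a four-carbon unit, C1–C5–C6–C7 (C1 = carbinol carbon, C5 = CH–O-isobutyryl, C6 = lactone CH–O, C7 = ring-fusion CH). The four-carbon unit is a furan whose ring oxygen becomes the tertiary C1 hydroxyl; the precursor is (R)-1-(furan-2-yl)butan-1-ol plus 1,3-dibromobutan-2-one. A zinc-mediated (4+3) cycloaddition of the derived methyl-oxyallyl cation forms C1–C10 and C7–C8 in one operation and sets C1 and C10, the carbinol (the future C2 ketone) steering the face. The C9 ketone then opens the oxygen bridge; C5–C7 are oxygenated and lactonised, and C9 is deoxygenated.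

Key step: step 2

Numbering (that of the target): C1 quaternary carbinol carbon; C2 side-chain carbonyl carbon, C3=C4, C15 its methyl; C5 CH–O–isobutyryl; C6 lactone CH–O; C7 ring-fusion CH; C8 and C9 ring CH2; C10 CH(CH3); C11 lactone CH(CH3); C12 lactone carbonyl. β is the face of the C1 hydroxyl, α the opposite face.

Assumption: the zinc alkoxide of the furyl carbinol delivers the oxyallyl cation to the furan face on which it lies, in the conformer whose carbinol C–H eclipses the adjacent ring C=C bond. On this model (R)-2 leads to the target series. If the opposite sense were found, (S)-2 (enantiomeric catalyst in step 1) would be carried through the same steps, since this centre is oxidised in step 12.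

Compounds 1, 3 and 9 are taken as commercially available.

Step 1
Reactants: 1 1-(furan-2-yl)butan-1-one
Product: 2 (R)-1-(furan-2-yl)butan-1-ol
Conditions: RuCl[(R,R)-TsDPEN](p-cymene) (1 mol %), HCO2H/Et3N, rt
Reagents that add atoms: none
Why: Noyori asymmetric transfer hydrogenation of a furyl alkyl ketone should deliver hydride to one carbonyl face under control of the (R,R)-diamine ligand, setting the (R)-carbinol that later directs the cycloaddition.

Step 2
Reactants: 2 (R)-1-(furan-2-yl)butan-1-ol; 3 1,3-dibromobutan-2-one
Product: 5 (1R,2R,5R)-1-[(1R)-1-hydroxybutyl]-2-methyl-8-oxabicyclo[3.2.1]oct-6-en-3-one, via zinc-bound oxyallyl cation 4 (not isolated)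
Conditions: Et2Zn (1.1 equiv), toluene/hexane, 0 °C; then 3, 0 °C to rt; aq. NH4Cl
Reagents that add atoms: none
Why: Diethylzinc converts 2 into its ethylzinc alkoxide, which undergoes bromine–zinc exchange with 3 and loses bromide to give the zinc-bound 1-methyl-2-oxyallyl cation 4, whose three-carbon 2π system adds across the 4π system of the furan, forming C7–C8 and C1–C10 in one operation. The closest known reaction type is the zinc-mediated (4+3) cycloaddition of oxyallyl cations from α,α'-dibromo ketones to furans, including its chelation-directed variant with free 2-furyl carbinols. The seven-membered carbocycle is closed intermolecularly as a cation (4π+2π) cycloaddition; in the stepwise limit the first bond is an electrophilic attack at the unsubstituted furan α-carbon and the second a 7-(enolendo)-exo-trig attack of the zinc enolate on the furan-derived oxocarbenium ion, the furan oxygen becoming the one-atom bridge. C1 and C7 (the furan face) are controlled by the (R)-carbinol through the alkoxide–zinc–oxyallyl chelate, and C10 by the extended transition state that this chelate enforces, which places the methyl group exo, syn to the oxygen bridge and hence cis to the future C1 hydroxyl. The step needs regioselectivity (CH(CH3) terminus at the substituted carbon C1) and exo selectivity; the first is secured because the first bond should form between the two unhindered termini (the CH2 end of the cation and the free furan α-carbon), the second by the zinc tether.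

Step 3
Reactants: 5 (1R,2R,5R)-1-[(1R)-1-hydroxybutyl]-2-methyl-8-oxabicyclo[3.2.1]oct-6-en-3-one
Product: 7 (6R,7R)-7-methyl-6-[(1R)-1-(triethylsilyloxy)butyl]-6-(triethylsilyloxy)cyclohepta-2,4-dien-1-one, via kinetic triethylsilyl enol ether 6 (not isolated)
Conditions: TESOTf (2.3 equiv), Et3N (3 equiv), CH2Cl2, −78 to −20 °C; aq. NaHCO3
Reagents that add atoms: triethylsilyl trifluoromethanesulfonate CC[Si](CC)(CC)OS(=O)(=O)C(F)(F)F
Why: Soft enolisation toward C8 (the C10 hydrogen is equatorial and stereoelectronically inert) followed by silyl-triflate-assisted β-elimination of the C7–O bridge bond, the retro-oxa-Michael ring opening known for 8-oxabicyclo[3.2.1]oct-6-en-3-ones, should give the dienone with the C1 oxygen silylated in the same flask, so that the tertiary alkoxide can neither re-add nor trigger retro-aldol cleavage of the C1–C10 bond.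

Step 4
Reactants: 7 (6R,7R)-7-methyl-6-[(1R)-1-(triethylsilyloxy)butyl]-6-(triethylsilyloxy)cyclohepta-2,4-dien-1-one
Product: 8 5α,6α-epoxide of 7
Conditions: mCPBA, NaHCO3, CH2Cl2, 0 °C
Reagents that add atoms: mCPBA OOC(=O)c1cccc(Cl)c1
Why: Prilezhaev epoxidation should occur at the more electron-rich γ,δ-alkene (C5=C6) of the dienone and anti to the pseudoaxial C1 silyloxy group (the bulky side chain lies pseudoequatorial), which sets the C5 oxygen on the α-face, trans to the C1 oxygen.

Step 5
Reactants: 8 5α,6α-epoxide of 7; 9 (diethoxyphosphoryl)acetic acid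
Product: 10 6β-[(diethoxyphosphoryl)acetoxy]-5α-hydroxy enone
Conditions: 9 (3 equiv), BF3·OEt2 (10 mol %), CH2Cl2, −40 to −10 °C
Reagents that add atoms: none
Why: Acid-catalysed SN2 opening of a vinyl epoxide by a carboxylic acid takes place at the allylic carbon with inversion, so the acyloxy group should enter C6 on the β-face, trans to the retained C5α hydroxyl, while the hindered C5 next to the quaternary centre stays untouched.

Step 6
Reactants: 10 6β-[(diethoxyphosphoryl)acetoxy]-5α-hydroxy enone
Product: 11 5α-isobutyrate of 10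
Conditions: (iPrCO)2O, DMAP, Et3N, CH2Cl2, rt
Reagents that add atoms: isobutyric anhydride CC(C)C(=O)OC(=O)C(C)C
Why: DMAP-catalysed acyl transfer to the only free hydroxyl installs the C5 isobutyrate without touching a stereocentre.

Step 7
Reactants: 11 5α-isobutyrate of 10
Product: 13 cis-fused α-methylene γ-lactone ketone, via phosphono lactone 12 (not isolated)
Conditions: NaH (1.1 equiv), THF, 0 °C to rt; then (CH2O)n, rt
Reagents that add atoms: formaldehyde (from paraformaldehyde) C=O
Why: The phosphonoacetate anion should add intramolecularly to the enone β-carbon C7 (5-exo-trig Michael addition), which can only give the cis-fused γ-lactone and so places C11 on the β-face of C7, syn to the C6 oxygen, and the resulting α-phosphono lactone anion is then methylenated by a Horner–Wadsworth–Emmons reaction with formaldehyde.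

Step 8
Reactants: 13 cis-fused α-methylene γ-lactone ketone
Product: 14 11,13-dihydro lactone ketone (C11 methyl cis to C8)
Conditions: H2 (1 atm), 10% Pd/C, EtOAc, rt
Reagents that add atoms: none
Why: Heterogeneous hydrogenation of the exocyclic methylene should deliver hydrogen from the convex face of the cis-fused bicyclic lactone, putting the C11 methyl on the concave face (H-11 cis to H-7) as in the target.

Step 9
Reactants: 14 11,13-dihydro lactone ketone
Product: 15 C9 tosylhydrazone of 14
Conditions: TsNHNH2, THF, 4 Å molecular sieves, 50 °C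
Reagents that add atoms: 4-methylbenzenesulfonohydrazide NNS(=O)(=O)c1ccc(C)cc1
Why: Condensation of the only ketone (C9) with tosylhydrazide gives the tosylhydrazone without affecting the esters, the lactone or the silyl ethers.

Step 10
Reactants: 15 C9 tosylhydrazone of 14
Product: 16 9-deoxo bis(triethylsilyl) ether
Conditions: catecholborane, CHCl3, 0 °C; then NaOAc·3H2O, reflux
Reagents that add atoms: none
Why: Caglioti-type reduction (hydroboration of the C=N bond, then acetate-induced loss of sulfinate and dinitrogen) converts the tosylhydrazone into the C9 methylene under conditions that spare esters and lactones.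

Step 11
Reactants: 16 9-deoxo bis(triethylsilyl) ether
Product: 17 C1,C2-diol
Conditions: HF·pyridine, THF/pyridine, 0 °C to rt
Reagents that add atoms: none
Why: Fluoride-mediated desilylation under mildly acidic conditions should free both hydroxyls without migration of the C5 isobutyrate, and it is done only now because, with the C9 ketone gone, the free C1 hydroxyl can no longer trigger retro-aldol cleavage.

Step 12
Reactants: 17 C1,C2-diol
Product: 19 (3R,3aS,6S,7S,8S,8aR)-7-[(2E)-but-2-enoyl]-7-hydroxy-3,6-dimethyl-2-oxooctahydro-2H-cyclohepta[b]furan-8-yl 2-methylpropanoate (target), via butanoyl ketone 18 (not isolated)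
Conditions: IBX (4 equiv), DMSO, rt then 75 °C
Reagents that add atoms: none
Why: IBX oxidises the secondary C2 alcohol to the ketone and, on warming, dehydrogenates that ketone at its only enolisable side (C3–C4, since C1 is quaternary) to the conjugated (E)-enone, while the tertiary alcohol, the esters and the lactone should be inert.

Compound list

1 | 1-(furan-2-yl)butan-1-one | CCCC(=O)c1ccco1 | starting material
2 | (R)-1-(furan-2-yl)butan-1-ol | CCC[C@@H](O)c1ccco1 | intermediate
3 | 1,3-dibromobutan-2-one (racemic) | CC(Br)C(=O)CBr | starting material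
4 | zinc-bound oxyallyl cation: 1-methyl-2-oxidoallyl cation bound through zinc to the alkoxide of 2, bromide | CCC[C@@H](O[Zn]OC(=C)[CH+]C)c1ccco1.[Br-] | intermediate
5 | (1R,2R,5R)-1-[(1R)-1-hydroxybutyl]-2-methyl-8-oxabicyclo[3.2.1]oct-6-en-3-one (methyl exo, syn to the oxygen bridge) | CCC[C@@H](O)[C@]1(O2)[C@@H](C)C(=O)C[C@@H]2C=C1 | intermediate
6 | kinetic triethylsilyl enol ether (C8=C9–OSiEt3) of the C2 triethylsilyl ether of 5 | CCC[C@@H](O[Si](CC)(CC)CC)[C@]1(O2)[C@@H](C)C(O[Si](CC)(CC)CC)=C[C@@H]2C=C1 | intermediate
7 | (6R,7R)-7-methyl-6-[(1R)-1-(triethylsilyloxy)butyl]-6-(triethylsilyloxy)cyclohepta-2,4-dien-1-one (C9 ketone, C7=C8 and C5=C6 alkenes, C1–OSiEt3 and C10–CH3 cis) | CCC[C@@H](O[Si](CC)(CC)CC)[C@]1(O[Si](CC)(CC)CC)[C@@H](C)C(=O)C=CC=C1 | intermediate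
8 | 5α,6α-epoxide of 7 (epoxide oxygen trans to the C1 silyloxy group) | CCC[C@@H](O[Si](CC)(CC)CC)[C@]1(O[Si](CC)(CC)CC)[C@@H](C)C(=O)C=C[C@@H]2O[C@H]12 | intermediate
9 | (diethoxyphosphoryl)acetic acid | OC(=O)CP(=O)(OCC)OCC | starting material
10 | 6β-[(diethoxyphosphoryl)acetoxy]-5α-hydroxy enone (C7=C8–C9=O; C1 and C10 as in 7) | CCC[C@@H](O[Si](CC)(CC)CC)[C@]1(O[Si](CC)(CC)CC)[C@@H](C)C(=O)C=C[C@@H](OC(=O)CP(=O)(OCC)OCC)[C@@H]1O | intermediate
11 | 5α-isobutyrate of 10 | CCC[C@@H](O[Si](CC)(CC)CC)[C@]1(O[Si](CC)(CC)CC)[C@@H](C)C(=O)C=C[C@@H](OC(=O)CP(=O)(OCC)OCC)[C@@H]1OC(=O)C(C)C | intermediate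
12 | phosphono lactone: cis-fused C6–O/C7 γ-lactone with diethoxyphosphoryl at C11 (C11 unassigned), C9 ketone | CCC[C@@H](O[Si](CC)(CC)CC)[C@]1(O[Si](CC)(CC)CC)[C@@H](C)C(=O)C[C@@H]2[C@@H](OC(=O)C2P(=O)(OCC)OCC)[C@@H]1OC(=O)C(C)C | intermediate
13 | cis-fused α-methylene γ-lactone ketone (C11=C13, C9 ketone) | CCC[C@@H](O[Si](CC)(CC)CC)[C@]1(O[Si](CC)(CC)CC)[C@@H](C)C(=O)C[C@@H]2[C@@H](OC(=O)C2=C)[C@@H]1OC(=O)C(C)C | intermediate
14 | 11,13-dihydro lactone ketone (C11 methyl cis to C8, H-11 cis to H-7) | CCC[C@@H](O[Si](CC)(CC)CC)[C@]1(O[Si](CC)(CC)CC)[C@@H](C)C(=O)C[C@@H]2[C@@H](OC(=O)[C@@H]2C)[C@@H]1OC(=O)C(C)C | intermediate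
15 | C9 tosylhydrazone of 14 | CCC[C@@H](O[Si](CC)(CC)CC)[C@]1(O[Si](CC)(CC)CC)[C@@H](C)C(=NNS(=O)(=O)c3ccc(C)cc3)C[C@@H]2[C@@H](OC(=O)[C@@H]2C)[C@@H]1OC(=O)C(C)C | intermediate
16 | 9-deoxo bis(triethylsilyl) ether (C9 methylene) | CCC[C@@H](O[Si](CC)(CC)CC)[C@]1(O[Si](CC)(CC)CC)[C@@H](C)CC[C@@H]2[C@@H](OC(=O)[C@@H]2C)[C@@H]1OC(=O)C(C)C | intermediate
17 | C1,C2-diol: target skeleton with a (1R)-1-hydroxybutyl group at C1 | CCC[C@@H](O)[C@]1(O)[C@@H](C)CC[C@@H]2[C@@H](OC(=O)[C@@H]2C)[C@@H]1OC(=O)C(C)C | intermediate
18 | butanoyl ketone: 3,4-dihydro derivative of the target | CCCC(=O)[C@]1(O)[C@@H](C)CC[C@@H]2[C@@H](OC(=O)[C@@H]2C)[C@@H]1OC(=O)C(C)C | intermediate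
19 | (3R,3aS,6S,7S,8S,8aR)-7-[(2E)-but-2-enoyl]-7-hydroxy-3,6-dimethyl-2-oxooctahydro-2H-cyclohepta[b]furan-8-yl 2-methylpropanoate | C/C=C/C(=O)[C@]1(O)[C@@H](C)CC[C@@H]2[C@@H](OC(=O)[C@@H]2C)[C@@H]1OC(=O)C(C)C | target

Total step count: 12. Longest linear sequence: 12 steps (1 to 19).

Steps most likely to fail

1. Step 2. The two termini of the unsymmetrical oxyallyl cation may not be differentiated (methyl-bearing terminus bonding to C7 instead of C1), or the exo orientation of the methyl group may erode in a less ordered transition state. Fallback, setting out from 2 and returning at 7: the cycloaddition is run with the symmetrical oxyallyl cation generated from 1,1,3,3-tetrabromopropan-2-one and Et2Zn, where neither regiochemistry nor a methyl configuration is at stake, to give the dibromo cycloadduct F1. Zn–Cu couple and NH4Cl in MeOH remove both bromines to give the nor-methyl bicyclic ketone F2. Ring opening with TESOTf/Et3N as in step 3 gives the nor-methyl dienone F3. Kinetic α'-deprotonation with LDA at −78 °C and alkylation with MeI, which should enter anti to the bulky C1 side chain, then gives 7.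

2. Step 4. The peracid oxygen may be delivered to the wrong face of the C5=C6 alkene (syn to the silyloxy group) if the two C1 substituents shield both faces to a similar degree. Fallback, from 7 to 8: steric control is replaced by hydroxyl direction. Selective methanolysis of the secondary silyl ether (PPTS, MeOH, 0 °C) gives the C2 alcohol F4. Its homoallylic hydroxyl, carried by the α-oriented side chain, directs a VO(acac)2/t-BuOOH epoxidation to the α-face to give the epoxy alcohol F5. Resilylation (TESCl, imidazole, DMF) gives 8.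

3. Step 5. The epoxide may open at C5 instead of C6, ionise with loss of the stereochemical inversion, or be intercepted by a silyl ether oxygen. Fallback, from 7 to 10: the two oxygens are introduced as a cis-diol and C6 is inverted afterwards. OsO4 (cat.)/NMO dihydroxylation of the γ,δ-alkene anti to the silyloxy group gives the 5α,6α-diol F6. A Mitsunobu esterification with 9 (PPh3, DIAD, THF), which should engage only the allylic, less hindered C6 hydroxyl and invert it, gives 10.

Further compounds

F1 | step 2 | 2,4-dibromo-1-[(1R)-1-hydroxybutyl]-8-oxabicyclo[3.2.1]oct-6-en-3-one (bridgeheads as in 5, bromine configurations unassigned) | CCC[C@@H](O)[C@]1(O2)C(Br)C(=O)C(Br)[C@@H]2C=C1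
F2 | step 2 | 1-[(1R)-1-hydroxybutyl]-8-oxabicyclo[3.2.1]oct-6-en-3-one (nor-methyl analogue of 5) | CCC[C@@H](O)[C@]1(O2)CC(=O)C[C@@H]2C=C1
F3 | step 2 | 6-[(1R)-1-(triethylsilyloxy)butyl]-6-(triethylsilyloxy)cyclohepta-2,4-dien-1-one (nor-methyl analogue of 7) | CCC[C@@H](O[Si](CC)(CC)CC)[C@]1(O[Si](CC)(CC)CC)CC(=O)C=CC=C1
F4 | step 4 | C2 alcohol: 7 without the secondary triethylsilyl group | CCC[C@@H](O)[C@]1(O[Si](CC)(CC)CC)[C@@H](C)C(=O)C=CC=C1
F5 | step 4 | epoxy alcohol: 8 without the secondary triethylsilyl group | CCC[C@@H](O)[C@]1(O[Si](CC)(CC)CC)[C@@H](C)C(=O)C=C[C@@H]2O[C@H]12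
F6 | step 5 | 5α,6α-diol of 7 | CCC[C@@H](O[Si](CC)(CC)CC)[C@]1(O[Si](CC)(CC)CC)[C@@H](C)C(=O)C=C[C@H](O)[C@@H]1O
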